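The earlier runs and the new flask are calculated on assumed constants; noise was put on by code.

| flask | X | D | remark | time |
|---|---|---|---|---|
| teal | 20 mM | 0.80 equiv | run made earlier |  |
| red | 20 mM | 1.8 equiv | run made earlier |  |
| flask | 20 mM | 1.20 equiv |  | 25 min |

- teal (time / min: E / %, X / %): 6.00: 35.3, 62.2; 8.00: 44.2, 54.0; 12.0: 56.8, 39.7; 15.0: 65.1, 32.1; 20.0: 71.7, 24.0
- red (time / min: E / %, X / %): 6.00: 38.7, 61.1; 8.00: 47.2, 52.8; 12.0: 61.8, 36.9; 15.0: 69.6, 29.0; 20.0: 79.9, 20.4

(readings scatter by 0.5 percentage points)

* when, up to 25 min, the flask holds most E
* the amount of E, in percent of the X charged, at that time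

1. I reckoned the effect of the time of reading, 25 min, on E in the flask through one count. From the red run, [X] fell at 0.0784 /min as a first-order reading, and I called this rate times the time the turnover count, 1.96. I took the part of X left in the flask as exp(-count) and E as the rest.

2. I tested the time first. Stopping at 20.0 min left 6.8 percentage points more X by this count, so the time mattered.

3. Next I tested the rate. The teal readings gave 0.0680 /min, and using that rate left 4.2 points more X, less than the time did.

4. The start of X, 20 mM, was the same in both runs and the flask. G was counted in E, so the split between them did not enter the count.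

5. Now the number. In the teal run D, at 0.80 equiv, was the limiting reagent, while the flask's 1.20 equiv stood above one equivalent, as the red run's did, so I used the red rate. That gave 85.9% of E in the flask at 25 min. E rose from each reading to the next in both runs, so I put the flask's highest E at 25 min.

6. The forecast said 84.5% at 25 min, with the grounds “Nothing consumes E overall, so E rises throughout”. My figure stood higher.

    G ⇌ E, rate k1*(cs1 - [E]) while solid is left; crystals form when [E] > cs1 (solubility = 1.30 mM, k = 7.08 /min)
    D + Z → E (k = 189 /M/min)
    X ⇌ Z (K = 0.630, k = 0.0834 /min)

7. The flask held most E at 25.0 min, namely 85.1%. X then stood at 14.0%, and exp(-count) gives 14.1%. Over 10 min, the same rate gives 45.7% of X, and the same flask read at that time held 44.8%.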